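The pitfall on a plate is to read percentages across wells of different solid charge: ash and larch hold the same partner, 0.75 M, yet at 8.00 h ash reads 2 % of target, less than the 20 % of larch.

| flask | solid substrate | partner | remark | time |
|---|---|---|---|---|
| larch | 0.34 M | 0.75 M | run made earlier |  |
| ash | 0.75 M | 0.75 M | run made earlier |  |
| cedar | 0.50 M | 1.1 M | run made earlier |  |
| flask | 0.50 M | 0.750 M |  | 10 h |

| run | time / h | target / % | solid product / % |
|---|---|---|---|
| larch | 1.33 | 6 | 0 |
| larch | 2.50 | 9 | 1 |
| larch | 4.00 | 11 | 0 |
| larch | 5.00 | 15 | 1 |
| larch | 6.00 | 16 | 0 |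
| larch | 8.00 | 20 | 0 |
| ash | 0.500 | 0 | 3 |
| ash | 1.50 | 0 | 0 |
| ash | 3.00 | 0 | 0 |
| ash | 4.00 | 3 | 0 |
| ash | 6.00 | 1 | 0 |
| ash | 8.00 | 2 | 0 |
| cedar | 0.667 | 6 | 1 |
| cedar | 2.00 | 9 | 2 |
| cedar | 4.00 | 15 | 1 |
| cedar | 6.00 | 17 | 0 |
| cedar | 8.00 | 19 | 2 |

(scatter of a reading: 2 percentage points)

- how much target and solid product together there is at 10 h, in percent of the solid substrate charged
- concentration of dissolved substrate in solution at 10 h, in percent of saturation

- amounts and yields of target count solid product too
- given per volume of solution although it is solid: solid substrate, solid product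
- at the start none of the solid substrate is in solution
- dissolved substrate means what is dissolved; the solid is not counted in it

Which run speaks for the flask? Cedar, which has the flask's solid charge, 0.50 M, and differs in partner.

What do you freeze? Two things. I assume dissolved substrate stays near saturation and partner stays at its charge, though no reading shows either. Target is then made in proportion to partner.

And the missing hours? Cedar's target rose from 15 % to 19 % over its last 4.00 h, so I continue that line to 21.0 % at 10 h. Its solid product readings top out at 2 %, the size of the scatter, so I drop them.

Your quantity? With 2.20 equivalents of partner in cedar, the yield per equivalent, meaning percent of solid charged at a given time and solid charge, divided by the equivalents of partner, is 9.55 %.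

Does it travel to another solid charge? No. At 8.00 h, ash reads 2.00 % per equivalent and cedar 8.64 %.

The flask, then? It has 1.50 equivalents, so I commit to 14.3 %, with the solution near saturation and no figure put on it.

The forecast said 10 % and 95 %, reasoning that “Most solid remains and reaction is slow, so the solution should be nearly saturated”.

The flask gives 12.2 % and 89.7 %, so my 14.3 % stands above the yield.

    solid product ⇌ target, rate k1*(cs1 - [target]) while solid is left; crystals form when [target] > cs1 (solubility = 0.220 M, k = 6.40 × 10⁻⁴ s⁻¹)
    solid substrate ⇌ dissolved substrate, rate k2*(cs2 - [dissolved substrate]) while solid is left; crystals form when [dissolved substrate] > cs2 (solubility = 0.0570 M, k = 7.20 × 10⁻⁴ s⁻¹)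
    target ⇌ isomer of the product (K = 0.220, k = 7.50 × 10⁻⁴ s⁻¹)
    solid substrate + target → side product (k = 2.30 × 10⁻⁴ M⁻¹ s⁻¹)
    dissolved substrate + partner → target (k = 1.40 × 10⁻⁴ M⁻¹ s⁻¹)

In the flask, dissolved substrate has a half-life of 2.0 h at 3.48 h by its turning into target with partner, short against 10 h. At 10.0 h it is made 1.01 times as fast as it is used up, a quasi-steady state, which is the frozen pool the yield per equivalent assumed.

A neighbouring flask has the same solid charge with 0.45 M of partner, so 9.55 % per equivalent gives 8.59 %. It computes to 6.59 %.

Readings and results were computed for substances that don't exist, noise included.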